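**Plan**

- Retrosynthesis: after removal of two MOM ethers, ring C of the flavanone is cut at C2–C3 and at O1–C8a together. This leaves an aldehyde (ring B with its fused dimethylpyran ring) and a ring A methyl ketone that carries fluorine at the future C8a. The ketone is cut at its aryl–acetyl and aryl–prenyl bonds back to 5-fluororesorcinol, the aldehyde at its formyl and pyran bonds back to 4-bromophenol and isoprene.
- Forward order: the dimethylpyran ring on ring B closes first (step 1). Ring A is dressed by two fluorine-directed metalations, prenyl then acetyl (steps 4 and 5). Ring C closes last, in one catalytic annulation that joins the two fragments (step 7), and deprotection ends the route.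
- Enabling feature: the acetyl group on C4a of ring A stands ortho to the C8a–F bond. Its methyl carbon (C3) is the enolate that attacks the aldehyde carbon (C2), its carbonyl (C4) activates C8a for ipso attack by the aldehyde-derived oxygen (O1), and the fluoride expelled there is the Lewis base that unmasks the next silyl enol ether. The single fluorine also fixes the prenyl group at C8 and not at C6.
- Stereochemistry: the only stereocentre, C2 (S), arises in step 7 under control of a chiral quaternary ammonium cation, the sole counter-ion of enolate and aldolate. Retro-aldol equilibration makes the step dynamic, and the acidic last step leaves C2 untouched.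

Key step: step 7

Remark on the chemistry: the sense of induction of the chiral ammonium cation in step 7 cannot be assigned in advance. The (S,S) catalyst is written, and its equally available (R,R) antipode is taken if the first experiment shows the (2R) series.

**Route**

Step 1
Reactants: 1 4-bromophenol
Product: 3 6-bromo-2,2-dimethylchroman, via 4-bromo-2-(3-methylbut-2-en-1-yl)phenol 2 (not isolated)
Conditions: isoprene, 85% H3PO4, toluene, 30 °C
Reagents that add atoms: isoprene, C=CC(C)=C
Why: Acid-catalysed Friedel–Crafts ortho-prenylation of the phenol (para position blocked by bromine) should give 2, whose hydroxyl then adds in Markovnikov fashion to the trisubstituted alkene and closes the 2,2-dimethylpyran ring; no stereocentre is formed.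

Step 2
Reactants: 3 6-bromo-2,2-dimethylchroman
Product: 6 2,2-dimethylchroman-6-carbaldehyde, via (2,2-dimethylchroman-6-yl)lithium 4 (not isolated), via lithium hemiaminolate 5 (not isolated)
Conditions: n-BuLi, THF, −78 °C; DMF, −78 → 0 °C; H2O
Reagents that add atoms: N,N-dimethylformamide, CN(C)C=O
Why: Bromine–lithium exchange followed by formylation of the aryllithium with DMF (Bouveault aldehyde synthesis) should place the formyl group at the carbon that carried bromine.

Step 3
Reactants: 7 5-fluororesorcinol
Product: 8 1-fluoro-3,5-bis(methoxymethoxy)benzene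
Conditions: MOMCl, i-Pr2NEt, CH2Cl2, 0 °C → rt
Reagents that add atoms: chloromethyl methyl ether, COCCl
Why: O-alkylation of both phenols (Williamson-type etherification) should give the bis-acetal, which is stable to the strong bases of steps 4 to 7 and assists the ortho-metalations.

Step 4
Reactants: 8 1-fluoro-3,5-bis(methoxymethoxy)benzene
Product: 11 1-fluoro-3,5-bis(methoxymethoxy)-2-(3-methylbut-2-en-1-yl)benzene, via aryllithium 9 (not isolated), via arylcopper 10 (not isolated)
Conditions: LiN(i-Pr)2, THF, −78 °C; CuBr·SMe2, −78 → −40 °C; prenyl bromide, −40 → 0 °C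
Reagents that add atoms: prenyl bromide (1-bromo-3-methylbut-2-ene), CC(C)=CCBr
Why: Directed ortho-metalation with an amide base, which selects by acidity, should remove the proton flanked by fluorine and an OMOM group (two equivalent sites) and not the one between the two OMOM groups, and the derived arylcopper should be alkylated at the primary carbon of prenyl bromide (SN2 allylic substitution).

Step 5
Reactants: 11 1-fluoro-3,5-bis(methoxymethoxy)-2-(3-methylbut-2-en-1-yl)benzene
Product: 14 1-[2-fluoro-4,6-bis(methoxymethoxy)-3-(3-methylbut-2-en-1-yl)phenyl]ethan-1-one, via aryllithium 12 (not isolated), via lithium hemiaminolate 13 (not isolated)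
Conditions: LiN(i-Pr)2, THF, −78 °C; MeC(O)N(OMe)Me, −78 → 0 °C; H2O
Reagents that add atoms: N-methoxy-N-methylacetamide, CC(=O)N(C)OC
Why: A second fluorine-directed ortho-metalation at the only remaining position flanked by fluorine and OMOM, then acyl transfer from the N-methoxy-N-methylamide through the chelated adduct 13, which releases the methyl ketone only on work-up, should give the ketone without over-addition.

Step 6
Reactants: 14 1-[2-fluoro-4,6-bis(methoxymethoxy)-3-(3-methylbut-2-en-1-yl)phenyl]ethan-1-one
Product: 16 ({1-[2-fluoro-4,6-bis(methoxymethoxy)-3-(3-methylbut-2-en-1-yl)phenyl]ethenyl}oxy)trimethylsilane, via lithium enolate 15 (not isolated)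
Conditions: LiN(i-Pr)2, THF, −78 °C; Me3SiCl, −78 → 0 °C; pentane, filtration, no aqueous work-up
Reagents that add atoms: chlorotrimethylsilane, C[Si](C)(C)Cl
Why: Kinetic deprotonation of the methyl ketone and O-silylation of the lithium enolate (silyl enol ether formation) should proceed cleanly, the aryl fluoride being inert at −78 °C.

Step 7
Reactants: 16 ({1-[2-fluoro-4,6-bis(methoxymethoxy)-3-(3-methylbut-2-en-1-yl)phenyl]ethenyl}oxy)trimethylsilane; 6 2,2-dimethylchroman-6-carbaldehyde
Product: 19 (2S)-2-(2,2-dimethylchroman-6-yl)-5,7-bis(methoxymethoxy)-8-(3-methylbut-2-en-1-yl)chroman-4-one, via ammonium enolate 17 (not isolated), via (S)-aldolate anion 18 (not isolated)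
Conditions: (S,S)-N-spiro bis(binaphthyl)ammonium bifluoride bearing 3,3'-bis[3,5-bis(trifluoromethyl)phenyl] groups (5 mol %, from the commercial bromide by ion exchange), 4 Å MS, THF, slow addition of 16, −40 → 0 °C
Reagents that add atoms: none
Why: Proposed new method: fluoride from the catalyst removes Me3Si from 16 to give the ammonium enolate 17, which adds through C3 to the aldehyde carbon of 6 (C2–C3 bond) to give aldolate 18, whose oxygen then displaces fluoride at C8a ortho to the C4 carbonyl (O1–C8a bond), and the expelled fluoride desilylates the next molecule of 16, so that Me3SiF should be the only co-product and no stoichiometric base is present. The closest known reaction types are the fluoride-initiated Mukaiyama aldol addition under chiral quaternary ammonium ion pairing and the intramolecular SNAr closure of beta-hydroxy ketones onto ortho-fluoroaryl ketones to give chroman-4-ones; their merger into a fluoride-relay annulation is the new element. Ring C closes by a 6-endo-trig oxa-conjugate addition–elimination at C8a, the negative charge being taken up by the C4a–C4=O unit in the transition state. The C2 stereocentre is set under catalyst control: every anionic intermediate is ion-paired only with the chiral cation, and because the aldol addition is reversible the two enantiomeric aldolates interconvert by retro-aldol and should be funnelled through the faster-closing diastereomeric ion pair to the (S) product, while in the limit of fast ring closure the facial selectivity of the ion-paired enolate addition decides instead. The step needs ring closure to outrun dehydration of the aldolate and base-induced ring-opening of 19, which the low temperature, the catalytic concentration of basic species and the poor leaving-group ability of unsolvated hydroxide should secure, and it needs O-arylation at C8a only, which is secured because C8a carries the single fluorine while C5 and C7 are blocked as ethers, so the prenyl group can end only at C8.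

Step 8
Reactants: 19 (2S)-2-(2,2-dimethylchroman-6-yl)-5,7-bis(methoxymethoxy)-8-(3-methylbut-2-en-1-yl)chroman-4-one
Product: 20 Euchrenone a16, (2S)-2-(2,2-dimethylchroman-6-yl)-5,7-dihydroxy-8-(3-methylbut-2-en-1-yl)chroman-4-one
Conditions: 3 M HCl, MeOH, 50 °C, short reaction time
Reagents that add atoms: none
Why: Acid-catalysed acetal solvolysis (transacetalisation to dimethoxymethane) should free both phenols, and since C2 is not enolisable and ring C does not open readily under acid, the (S) configuration should be retained.

**Compound list**

1 | 4-bromophenol | Oc1ccc(Br)cc1 | starting material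
2 | 4-bromo-2-(3-methylbut-2-en-1-yl)phenol | CC(C)=CCc1cc(Br)ccc1O | intermediate (not isolated)
3 | 6-bromo-2,2-dimethylchroman | CC1(C)CCc2cc(Br)ccc2O1 | intermediate
4 | (2,2-dimethylchroman-6-yl)lithium | [Li]c1ccc2OC(C)(C)CCc2c1 | intermediate (not isolated)
5 | lithium (dimethylamino)(2,2-dimethylchroman-6-yl)methanolate, racemic | [Li]OC(N(C)C)c1ccc2OC(C)(C)CCc2c1 | intermediate (not isolated)
6 | 2,2-dimethylchroman-6-carbaldehyde | O=Cc1ccc2OC(C)(C)CCc2c1 | intermediate
7 | 5-fluororesorcinol (5-fluorobenzene-1,3-diol) | Oc1cc(O)cc(F)c1 | starting material
8 | 1-fluoro-3,5-bis(methoxymethoxy)benzene | COCOc1cc(F)cc(OCOC)c1 | intermediate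
9 | [2-fluoro-4,6-bis(methoxymethoxy)phenyl]lithium | [Li]c1c(F)cc(OCOC)cc1OCOC | intermediate (not isolated)
10 | [2-fluoro-4,6-bis(methoxymethoxy)phenyl]copper | [Cu]c1c(F)cc(OCOC)cc1OCOC | intermediate (not isolated)
11 | 1-fluoro-3,5-bis(methoxymethoxy)-2-(3-methylbut-2-en-1-yl)benzene | CC(C)=CCc1c(F)cc(OCOC)cc1OCOC | intermediate
12 | [2-fluoro-4,6-bis(methoxymethoxy)-3-(3-methylbut-2-en-1-yl)phenyl]lithium | [Li]c1c(F)c(CC=C(C)C)c(OCOC)cc1OCOC | intermediate (not isolated)
13 | lithium 1-[2-fluoro-4,6-bis(methoxymethoxy)-3-(3-methylbut-2-en-1-yl)phenyl]-1-[methoxy(methyl)amino]ethan-1-olate, racemic | CC(O[Li])(N(C)OC)c1c(F)c(CC=C(C)C)c(OCOC)cc1OCOC | intermediate (not isolated)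
14 | 1-[2-fluoro-4,6-bis(methoxymethoxy)-3-(3-methylbut-2-en-1-yl)phenyl]ethan-1-one | CC(=O)c1c(F)c(CC=C(C)C)c(OCOC)cc1OCOC | intermediate
15 | lithium 1-[2-fluoro-4,6-bis(methoxymethoxy)-3-(3-methylbut-2-en-1-yl)phenyl]ethen-1-olate | C=C(O[Li])c1c(F)c(CC=C(C)C)c(OCOC)cc1OCOC | intermediate (not isolated)
16 | ({1-[2-fluoro-4,6-bis(methoxymethoxy)-3-(3-methylbut-2-en-1-yl)phenyl]ethenyl}oxy)trimethylsilane | C=C(O[Si](C)(C)C)c1c(F)c(CC=C(C)C)c(OCOC)cc1OCOC | intermediate
17 | 1-[2-fluoro-4,6-bis(methoxymethoxy)-3-(3-methylbut-2-en-1-yl)phenyl]ethen-1-olate anion, drawn without its counter-ion, which is the chiral ammonium cation of the catalyst | C=C([O-])c1c(F)c(CC=C(C)C)c(OCOC)cc1OCOC | intermediate (not isolated)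
18 | (1S)-1-(2,2-dimethylchroman-6-yl)-3-[2-fluoro-4,6-bis(methoxymethoxy)-3-(3-methylbut-2-en-1-yl)phenyl]-3-oxopropan-1-olate anion, drawn without its counter-ion, which is the chiral ammonium cation of the catalyst | [O-][C@H](c1ccc2OC(C)(C)CCc2c1)CC(=O)c1c(F)c(CC=C(C)C)c(OCOC)cc1OCOC | intermediate (not isolated)
19 | (2S)-2-(2,2-dimethylchroman-6-yl)-5,7-bis(methoxymethoxy)-8-(3-methylbut-2-en-1-yl)chroman-4-one | CC(C)=CCc1c(OCOC)cc(OCOC)c2c1O[C@H](c1ccc3c(c1)CCC(C)(C)O3)CC2=O | intermediate
20 | Euchrenone a16, (2S)-2-(2,2-dimethylchroman-6-yl)-5,7-dihydroxy-8-(3-methylbut-2-en-1-yl)chroman-4-one | CC(C)=CCc1c(O)cc(O)c2c1O[C@H](c1ccc3c(c1)CCC(C)(C)O3)CC2=O | target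

**Count and risks**

Total step count: 8. Longest linear sequence: 6 steps (steps 3, 4, 5, 6, 7, 8, from 5-fluororesorcinol); the aldehyde branch (steps 1 and 2) joins at step 7.

Steps most likely to fail:

1. Step 7 (proposed new method). The ion-paired enolate may add with poor facial discrimination, ring closure may lose the race to dehydration of the aldolate or to silyl transfer, and the product may ring-open and re-close under the basic chain carriers, so that enantiomeric purity or conversion falls short. The fallback uses known chemistry only, sets out from ketone 14 and bromide 3, and comes back to the route at 19.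
   - Claisen condensation of 14 with ethyl formate (NaH, THF) should give the sodium enolate of the beta-keto aldehyde F1.
   - On warming in DMF, F1 should close by intramolecular SNAr of the enolate oxygen at the C–F carbon to the chromone F2.
   - Bromide 3 is taken through aryllithium 4 (n-BuLi; B(OMe)3; aqueous acid) to the boronic acid F3.
   - Enantioselective conjugate addition of F3 to F2 (Pd(OCOCF3)2, 4-tert-butyl-2-(pyridin-2-yl)-4,5-dihydrooxazole of the antipode that leads to 2S, NH4PF6, H2O, ClCH2CH2Cl, 60 °C) should then set C2 under ligand control in a base-free medium and give 19, which goes on to step 8.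

2. Step 5. Proton transfer from the enolisable acetamide to the hindered aryllithium instead of acyl transfer, competing metalation at the benzylic–allylic CH2 of the prenyl group, and loss of LiF to an aryne on warming may each lower the conversion. The fallback sets out from 11 and comes back at 14: aryllithium 12, generated as before, is trapped at −78 °C with acetaldehyde, a smaller and faster electrophile, to give the carbinol F4, which is then oxidised (Dess–Martin oxidation, CH2Cl2, rt) to 14.

3. Step 8. Acid-catalysed addition of the C7 hydroxyl to the neighbouring prenyl double bond (closure of a second dimethylpyran ring) and partial loss of configuration by acid-promoted opening of ring C may accompany the solvolysis. The fallback sets out from 19 and comes back at 20: TMSOTf and 2,2'-bipyridyl in CH2Cl2 at 0 °C should convert both aryl MOM ethers, without free protic acid, into the bis(trimethylsilyl) ether F5, which is hydrolysed with water at neutral pH to 20.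

**Further compounds**

F1 | step 7 | sodium (Z)-3-[2-fluoro-4,6-bis(methoxymethoxy)-3-(3-methylbut-2-en-1-yl)phenyl]-3-oxoprop-1-en-1-olate | [Na+].[O-]/C=C\C(=O)c1c(F)c(CC=C(C)C)c(OCOC)cc1OCOC
F2 | step 7 | 5,7-bis(methoxymethoxy)-8-(3-methylbut-2-en-1-yl)-4H-chromen-4-one | O=c1ccoc2c(CC=C(C)C)c(OCOC)cc(OCOC)c12
F3 | step 7 | (2,2-dimethylchroman-6-yl)boronic acid | OB(O)c1ccc2OC(C)(C)CCc2c1
F4 | step 5 | 1-[2-fluoro-4,6-bis(methoxymethoxy)-3-(3-methylbut-2-en-1-yl)phenyl]ethan-1-ol, racemic | CC(O)c1c(F)c(CC=C(C)C)c(OCOC)cc1OCOC
F5 | step 8 | (2S)-2-(2,2-dimethylchroman-6-yl)-8-(3-methylbut-2-en-1-yl)-5,7-bis(trimethylsilyloxy)chroman-4-one | CC(C)=CCc1c(O[Si](C)(C)C)cc(O[Si](C)(C)C)c2c1O[C@H](c1ccc3c(c1)CCC(C)(C)O3)CC2=O
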